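Substrate meets reagent, and if reagent stays near a constant c̄ (pseudo-first-order), the logarithm of the substrate fraction grows linearly in time with rate constant k. Target trails that loss by a lag τ.

| flask | substrate | reagent | remark | time |
|---|---|---|---|---|
| spring | 11 mM | 10.5 mM | run made earlier |  |
| theta | 2.5 mM | 15.0 mM |  | 1.0 h |
| delta | 10 mM | 10.5 mM |  | 1.0 h |

- spring (time / min: target / %, substrate / %): 1.50: 0, 99.0; 3.00: 0, 97.4; 5.00: 0.9, 95.3; 8.00: 1.2, 94.1; 12.0: 2.4, 90.4; 20.0: 4.8, 85.5

(scatter of a reading: 0.5 percentage points)

1. the flask that ends with the higher amount of target, in percent of the substrate charged, or "neither" when 2 percentage points or less lies between them (theta / delta / neither)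
2. final target, as a percentage of the substrate charged, in theta
3. final target, as a percentage of the substrate charged, in delta



While the intermediate pool fills, target over substrate lost equals t/(2τ). The reckoning here, taking one reagent per substrate, uses

y = 1 − exp(−E), with E = k c̄ (t − τ),

where y is target as a fraction of substrate charged and c̄ is the charge less half of what has reacted.

In logarithms, a fractional error in k, c̄ or t − τ is the same fractional error in E. Time and reagent charge are given exactly. Substrate charge enters through c̄, and it equals 16.7% of the reagent in theta but 95.2% in delta. Scatter gives k an error of 3.45%, from substrate lost, and τ an error of 10.4%, from target, which is larger. The target reading at 20.0 min is therefore the one to know well.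

The spring run gives

k = 0.807 L mol⁻¹ min⁻¹

lag τ = 30.2 min

theta: c̄ = 14.6 mM, E = 0.352, y = 29.6%

delta: c̄ = 9.38 mM, y = 20.2%

The scatter in τ moves theta by 2.6 percentage points.

The forecast, reading the intermediate “with a lifetime near 20 min”, names theta, with 36% in theta and 21% in delta. Its theta stands above this reckoning.

The flasks give theta, with 30.9% in theta and 21.0% in delta.

    substrate + reagent → intermediate + released group (k = 0.820 L mol⁻¹ min⁻¹)
    intermediate ⇌ target (K = 9.60, k = 0.0386 min⁻¹)
    intermediate ⇌ isomer of the product (K = 3.00, k = 0.00160 min⁻¹)
    target → over-reaction product (k = 3.48 × 10⁻⁵ min⁻¹)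

In theta, 50.5% of the substrate has reacted while target stands at 30.9%, and the lag τ equals 50.3% of the time. The time allowed is the main reason for theta's shortfall: target stands at 30.9% at the asked time, against 81.4% after 10.0 h. A neighbour flask, delta charged with 18 mM of reagent, has c̄ = 16.2 mM, so the same lag gives y = 32.3%. That neighbour flask ends with 32.6% of target.

(All runs are simulated for substances that don't exist, noise included.)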